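**Retrosynthetic overview**

1. The target is a 2,4-cis (2S,4S)-7,3',4'-trihydroxyflavan joined through C4 to C8 of (+)-catechin. The last disconnection is the C3=C4 bond of the perbenzylated 4-aryl-2H-chromene 16: hydrogenation from the face opposite the C2 aryl group sets C4 and removes all eight benzyl groups.
2. Ring C of the upper unit is opened at C2–C3 and O1–C8a: aldehyde 11 is inserted between an alkenyl nucleophile at C3 and an aryne carbon at C8a of upper ring A.
3. Enabling feature: in upper ring A, C8a is ortho to C4a (the carbon bearing C4), and C8 lies between C8a and the oxygen-bearing C7. A fluorine at C8a makes C8–H the most acidic ring hydrogen, so base gives the C8–C8a aryne. The C7 oxygen beside C8 and the cis C3=C4 tether beside C8a both send the C2 alkoxide to C8a.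
4. The precursor, Z-alkenyl iodide 10, comes from syn-hydroarylation of alkynylsilane 8 with 8-iodo-penta-O-benzylcatechin 4, followed by iododesilylation.
5. Ring order: the lower catechin rings come intact from (+)-catechin, upper ring A from 3-fluoro-4-iodophenol, and upper ring C is the only ring formed (step 8).

Key step: step 8

Remark: rotation about the C4–C8 interflavan bond is taken as free, so no axial descriptor is assigned; 16 and 17 may appear as rotamers in solution.

**Route**

Step 1
Reactants: 1 (+)-catechin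
Product: 2 5,7,3',4'-tetra-O-benzylcatechin
Conditions: BnBr (4.4 equiv), K2CO3, DMF, 0 °C → rt
Reagents that add atoms: benzyl bromide, BrCc1ccccc1
Why: Williamson etherification under carbonate base should cap the four phenols and leave the less acidic secondary 3-OH free; no stereocentre is touched.

Step 2
Reactants: 2 5,7,3',4'-tetra-O-benzylcatechin
Product: 3 3,5,7,3',4'-penta-O-benzylcatechin
Conditions: NaH, BnBr, Bu4NI (cat.), DMF, 0 °C → rt
Reagents that add atoms: benzyl bromide, BrCc1ccccc1
Why: Williamson etherification of the sodium alkoxide of the 3-OH; with the phenols capped, C2 cannot epimerise through a quinone methide.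

Step 3
Reactants: 3 3,5,7,3',4'-penta-O-benzylcatechin
Product: 4 8-iodo-3,5,7,3',4'-penta-O-benzylcatechin
Conditions: N-iodosuccinimide (1.0 equiv), CH2Cl2, −20 °C → rt, dark
Reagents that add atoms: N-iodosuccinimide, O=C1CCC(=O)N1I
Why: electrophilic aromatic iodination of the phloroglucinol-type ring is expected at C8, which is less hindered than C6 (flanked by two benzyloxy groups), by analogy with the C8-selective halogenation of benzylated catechins.

Step 4
Reactants: 5 3-fluoro-4-iodophenol
Product: 6 4-(benzyloxy)-2-fluoro-1-iodobenzene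
Conditions: BnBr, K2CO3, acetone, reflux
Reagents that add atoms: benzyl bromide, BrCc1ccccc1
Why: Williamson etherification of the phenol; the aryl halides are inert.

Step 5
Reactants: 6 4-(benzyloxy)-2-fluoro-1-iodobenzene; 7 ethynyltrimethylsilane
Product: 8 {[4-(benzyloxy)-2-fluorophenyl]ethynyl}trimethylsilane
Conditions: PdCl2(PPh3)2 (cat.), CuI (cat.), Et3N, THF, rt
Reagents that add atoms: none
Why: Sonogashira coupling at the C–I bond; the C–F bond does not react.

Step 6
Reactants: 4 8-iodo-3,5,7,3',4'-penta-O-benzylcatechin; 8 {[4-(benzyloxy)-2-fluorophenyl]ethynyl}trimethylsilane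
Product: 9 (Z)-[2-(4-benzyloxy-2-fluorophenyl)-2-(3,5,7,3',4'-penta-O-benzylcatechin-8-yl)ethenyl]trimethylsilane (silicon cis to the fluoroaryl ring)
Conditions: Pd(OAc)2 (cat.), PPh3, HCO2H, Et3N, DMF, 60 °C
Reagents that add atoms: none
Why: reductive Heck-type syn-hydroarylation of an aryl(silyl)alkyne: zerovalent palladium inserts into the C8–I bond of 4, the aryl group adds to the alkyne carbon remote from silicon, and formate replaces palladium by hydrogen with retention, so the catechin ring ends cis to hydrogen and silicon cis to the fluoroaryl ring.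

Step 7
Reactants: 9 (Z)-alkenylsilane
Product: 10 (Z)-8-[1-(4-benzyloxy-2-fluorophenyl)-2-iodoethenyl]-3,5,7,3',4'-penta-O-benzylcatechin (iodine cis to the fluoroaryl ring)
Conditions: N-iodosuccinimide (1.05 equiv), MeCN–CH2Cl2, 0 °C, dark
Reagents that add atoms: N-iodosuccinimide, O=C1CCC(=O)N1I
Why: electrophilic ipso-iododesilylation: iodine attacks the silicon-bearing carbon and the β-silyl cation loses silicon with retention of geometry; this carbon should be more nucleophilic than the hindered C6 of the catechin ring.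

Step 8
Reactants: 10 (Z)-alkenyl iodide; 11 3,4-bis(benzyloxy)benzaldehyde
Product: 16 (2S)-7-(benzyloxy)-2-[3,4-bis(benzyloxy)phenyl]-4-(3,5,7,3',4'-penta-O-benzylcatechin-8-yl)-2H-chromene, via alkenyllithium 12 (not isolated), via alkenyl(ethyl)zinc 13 (not isolated), via ethylzinc (S)-alkoxide 14 (not isolated), via aryne alkoxide 15 (not isolated)
Conditions: t-BuLi (2.0 equiv), Et2O, −78 °C; EtZnCl, −78 → 0 °C; N,N,N',N'-tetraethylethylenediamine, (−)-MIB [(2S)-3-exo-morpholinoisoborneol, 10 mol %], 11 (0.9 equiv), toluene, 0 °C; then LiN(iPr)2 (4 equiv), THF, −78 → 0 °C; aq NH4Cl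
Reagents that add atoms: none
Why: Iodine–lithium exchange with retention and transmetalation give the alkenyl(ethyl)zinc, whose alkenyl group the (−)-MIB–zinc catalyst is expected to transfer to the Si face of 11 (catalytic asymmetric alkenylzinc addition to an aldehyde; the diamine masks the lithium halides that would cause a racemic background), which forms C2–C3 and sets C2 as S under catalyst control. LiN(iPr)2 then removes the ring A hydrogen at C8, the most acidic arene hydrogen because it lies between the fluorine at C8a and the benzyloxy group at C7, and loss of LiF on warming gives the C8–C8a aryne (aryne generation from a 3-fluoroanisole-type arene by a lithium amide). The alkoxide oxygen adds to C8a in a 6-exo-dig closure of ring C (intramolecular alkoxide capture of an aryne), and the C8 aryl anion is protonated by diisopropylamine or on quench. The regiochemistry at the triple bond is secured twice: the cis alkene holds the oxygen within reach of C8a only, and the C7 oxygen beside C8 polarises the aryne so that the nucleophile enters at the remote carbon C8a while the charge develops at C8. Chemoselectivity rests on the faster transfer of alkenyl than ethyl from zinc and on the low temperature, at which the benzyl ethers should not be metalated; direct displacement of fluoride at C8a would give the same product.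

Step 9
Reactants: 16 (2S)-4-aryl-2H-chromene
Product: 17 (2R,3S)-2-(3,4-dihydroxyphenyl)-8-[(2S,4S)-2-(3,4-dihydroxyphenyl)-7-hydroxychroman-4-yl]chromane-3,5,7-triol (CNP0227165.3)
Conditions: H2 (1 atm), Pd(OH)2/C, THF–MeOH, rt
Reagents that add atoms: none
Why: heterogeneous hydrogenation should add H2 to the C3=C4 bond from the face opposite the C2 aryl group, so the C4 hydrogen is cis to the C2 hydrogen and C4 becomes S (2,4-cis), while the eight benzyl ethers are cleaved by hydrogenolysis; the cyclic benzylic C2–O bonds of flavans are expected to survive these mild conditions.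

**Compound list**

1 | (+)-catechin, (2R,3S)-2-(3,4-dihydroxyphenyl)chromane-3,5,7-triol | Oc1cc(O)c2c(c1)O[C@H](c1ccc(O)c(O)c1)[C@@H](O)C2 | starting material
2 | 5,7,3',4'-tetra-O-benzylcatechin | c1c(OCc4ccccc4)cc(OCc4ccccc4)c2c1O[C@H](c3ccc(OCc4ccccc4)c(OCc4ccccc4)c3)[C@@H](O)C2 | intermediate
3 | 3,5,7,3',4'-penta-O-benzylcatechin | c1c(OCc4ccccc4)cc(OCc4ccccc4)c2c1O[C@H](c3ccc(OCc4ccccc4)c(OCc4ccccc4)c3)[C@@H](OCc4ccccc4)C2 | intermediate
4 | 8-iodo-3,5,7,3',4'-penta-O-benzylcatechin | Ic1c(OCc4ccccc4)cc(OCc4ccccc4)c2c1O[C@H](c3ccc(OCc4ccccc4)c(OCc4ccccc4)c3)[C@@H](OCc4ccccc4)C2 | intermediate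
5 | 3-fluoro-4-iodophenol | Oc1ccc(I)c(F)c1 | starting material
6 | 4-(benzyloxy)-2-fluoro-1-iodobenzene | Fc1cc(OCc2ccccc2)ccc1I | intermediate
7 | ethynyltrimethylsilane | C#C[Si](C)(C)C | starting material
8 | {[4-(benzyloxy)-2-fluorophenyl]ethynyl}trimethylsilane | C[Si](C)(C)C#Cc1ccc(OCc2ccccc2)cc1F | intermediate
9 | (Z)-[2-(4-benzyloxy-2-fluorophenyl)-2-(penta-O-benzylcatechin-8-yl)ethenyl]trimethylsilane, silicon cis to the fluoroaryl ring | C[Si](C)(C)/C=C(/c1c(OCc4ccccc4)cc(OCc4ccccc4)c2c1O[C@H](c3ccc(OCc4ccccc4)c(OCc4ccccc4)c3)[C@@H](OCc4ccccc4)C2)c5ccc(OCc4ccccc4)cc5F | intermediate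
10 | (Z)-8-[1-(4-benzyloxy-2-fluorophenyl)-2-iodoethenyl]-penta-O-benzylcatechin, iodine cis to the fluoroaryl ring | I/C=C(/c1c(OCc4ccccc4)cc(OCc4ccccc4)c2c1O[C@H](c3ccc(OCc4ccccc4)c(OCc4ccccc4)c3)[C@@H](OCc4ccccc4)C2)c5ccc(OCc4ccccc4)cc5F | intermediate
11 | 3,4-bis(benzyloxy)benzaldehyde | O=Cc1ccc(OCc2ccccc2)c(OCc2ccccc2)c1 | starting material
12 | (Z)-alkenyllithium, 10 with lithium in place of iodine (not isolated) | [Li]/C=C(/c1c(OCc4ccccc4)cc(OCc4ccccc4)c2c1O[C@H](c3ccc(OCc4ccccc4)c(OCc4ccccc4)c3)[C@@H](OCc4ccccc4)C2)c5ccc(OCc4ccccc4)cc5F | intermediate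
13 | (Z)-alkenyl(ethyl)zinc, 10 with ethylzinc in place of iodine (not isolated) | CC[Zn]/C=C(/c1c(OCc4ccccc4)cc(OCc4ccccc4)c2c1O[C@H](c3ccc(OCc4ccccc4)c(OCc4ccccc4)c3)[C@@H](OCc4ccccc4)C2)c5ccc(OCc4ccccc4)cc5F | intermediate
14 | ethylzinc alkoxide of (1S,2Z)-1-[3,4-bis(benzyloxy)phenyl]-3-(4-benzyloxy-2-fluorophenyl)-3-(penta-O-benzylcatechin-8-yl)prop-2-en-1-ol (not isolated) | CC[Zn]O[C@H](c6ccc(OCc4ccccc4)c(OCc4ccccc4)c6)/C=C(/c1c(OCc4ccccc4)cc(OCc4ccccc4)c2c1O[C@H](c3ccc(OCc4ccccc4)c(OCc4ccccc4)c3)[C@@H](OCc4ccccc4)C2)c5ccc(OCc4ccccc4)cc5F | intermediate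
15 | lithium alkoxide of the aryne derived from 14: fluorine at C8a and hydrogen at C8 of ring A removed, C8–C8a triple bond (not isolated) | [Li]O[C@H](c6ccc(OCc4ccccc4)c(OCc4ccccc4)c6)/C=C(/c1c(OCc4ccccc4)cc(OCc4ccccc4)c2c1O[C@H](c3ccc(OCc4ccccc4)c(OCc4ccccc4)c3)[C@@H](OCc4ccccc4)C2)C5=CC=C(OCc4ccccc4)C#C5 | intermediate
16 | (2S)-7-(benzyloxy)-2-[3,4-bis(benzyloxy)phenyl]-4-(3,5,7,3',4'-penta-O-benzylcatechin-8-yl)-2H-chromene | c4ccccc4COc1ccc2c(c1)O[C@H](c6ccc(OCc4ccccc4)c(OCc4ccccc4)c6)C=C2c1c(OCc4ccccc4)cc(OCc4ccccc4)c2c1O[C@H](c3ccc(OCc4ccccc4)c(OCc4ccccc4)c3)[C@@H](OCc4ccccc4)C2 | intermediate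
17 | (2R,3S)-2-(3,4-dihydroxyphenyl)-8-[(2S,4S)-2-(3,4-dihydroxyphenyl)-7-hydroxychroman-4-yl]chromane-3,5,7-triol (CNP0227165.3) | Oc1ccc2c(c1)O[C@H](c1ccc(O)c(O)c1)C[C@@H]2c1c(O)cc(O)c2c1O[C@H](c1ccc(O)c(O)c1)[C@@H](O)C2 | target

**Step count**

Total steps: 9.
Longest linear sequence: 7 steps (steps 1, 2, 3, 6, 7, 8, 9; compounds 1 → 2 → 3 → 4 → 9 → 10 → 16 → 17).

**Steps most likely to fail**

Step 8. Two processes may fail: facial selection in the zinc-mediated transfer of so hindered an alkenyl group may be poor, and the aryne may be intercepted by the amide base or preceded by metalation of benzyl ethers before the alkoxide closes the ring. The fallback separates the events and uses known chemistry; it sets out from 10 and comes back at 16. Iodine–lithium exchange on 10 (t-BuLi, Et2O, −78 °C) and uncatalysed addition to 11 would give the allylic alcohol F1 as a mixture of C2 epimers. Oxidation with MnO2 would give the enone F2. Corey–Bakshi–Shibata reduction (2-methyl-CBS-oxazaborolidine, catecholborane, toluene, −78 °C), with the catalyst enantiomer that delivers hydride to the Re face, should give the (S)-alcohol F3. Ring closure by direct intramolecular SNAr displacement of the fluoride by the sodium alkoxide (NaH, DMF, 60 °C) would then give 16.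

Step 6. Oxidative addition and carbopalladation of the doubly ortho-oxygenated aryl iodide may be slow, so that formate reduction of the aryl–palladium species (loss of iodine without coupling) wins, or the alkenyl–palladium intermediate may isomerise and erode the syn geometry. The fallback reverses the polarity of the aryl partner; it sets out from 4 and comes back at 9. Iodine–lithium exchange on 4 (n-BuLi, THF, −78 °C) and quenching with 2-isopropoxy-4,4,5,5-tetramethyl-1,3,2-dioxaborolane would give the 8-boronate F4. Syn-hydroarylation of 8 with F4 catalysed by [Rh(OH)(cod)]2 in dioxane–water at 80 °C, with the aryl group adding to the alkyne carbon remote from silicon, should give 9.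

Step 7. Iodination of the electron-rich catechin ring at C6 may compete with attack at the silicon-bearing carbon, or the alkene geometry may be lost through a long-lived diaryl-stabilised cation. The fallback replaces electrophilic iododesilylation by iodination of a boronate ate complex, which is selective for the boron-bearing carbon; it sets out from 4 and comes back at 10. Sonogashira coupling of 4 with 7 would give F5, and K2CO3 in MeOH would give the terminal alkyne F6. Copper-catalysed syn-arylboration of F6 (CuCl, PCy3, NaOtBu, B2pin2, aryl iodide 6, THF) puts boron on the terminal carbon and the fluoroaryl group cis to it, giving the alkenylboronate F7. Treatment of F7 with I2 and NaOH in THF–water should give 10 with retention.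

Further compounds
F1 | step 8 | (2Z)-1-[3,4-bis(benzyloxy)phenyl]-3-(4-benzyloxy-2-fluorophenyl)-3-(penta-O-benzylcatechin-8-yl)prop-2-en-1-ol, mixture of C1 epimers | OC(c6ccc(OCc4ccccc4)c(OCc4ccccc4)c6)/C=C(/c1c(OCc4ccccc4)cc(OCc4ccccc4)c2c1O[C@H](c3ccc(OCc4ccccc4)c(OCc4ccccc4)c3)[C@@H](OCc4ccccc4)C2)c5ccc(OCc4ccccc4)cc5F
F2 | step 8 | (2Z)-1-[3,4-bis(benzyloxy)phenyl]-3-(4-benzyloxy-2-fluorophenyl)-3-(penta-O-benzylcatechin-8-yl)prop-2-en-1-one | O=C(c6ccc(OCc4ccccc4)c(OCc4ccccc4)c6)/C=C(/c1c(OCc4ccccc4)cc(OCc4ccccc4)c2c1O[C@H](c3ccc(OCc4ccccc4)c(OCc4ccccc4)c3)[C@@H](OCc4ccccc4)C2)c5ccc(OCc4ccccc4)cc5F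
F3 | step 8 | (1S,2Z)-1-[3,4-bis(benzyloxy)phenyl]-3-(4-benzyloxy-2-fluorophenyl)-3-(penta-O-benzylcatechin-8-yl)prop-2-en-1-ol | O[C@H](c6ccc(OCc4ccccc4)c(OCc4ccccc4)c6)/C=C(/c1c(OCc4ccccc4)cc(OCc4ccccc4)c2c1O[C@H](c3ccc(OCc4ccccc4)c(OCc4ccccc4)c3)[C@@H](OCc4ccccc4)C2)c5ccc(OCc4ccccc4)cc5F
F4 | step 6 | 3,5,7,3',4'-penta-O-benzyl-8-(4,4,5,5-tetramethyl-1,3,2-dioxaborolan-2-yl)catechin | CC1(C)OB(OC1(C)C)c1c(OCc4ccccc4)cc(OCc4ccccc4)c2c1O[C@H](c3ccc(OCc4ccccc4)c(OCc4ccccc4)c3)[C@@H](OCc4ccccc4)C2
F5 | step 7 | 3,5,7,3',4'-penta-O-benzyl-8-[(trimethylsilyl)ethynyl]catechin | C[Si](C)(C)C#Cc1c(OCc4ccccc4)cc(OCc4ccccc4)c2c1O[C@H](c3ccc(OCc4ccccc4)c(OCc4ccccc4)c3)[C@@H](OCc4ccccc4)C2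
F6 | step 7 | 3,5,7,3',4'-penta-O-benzyl-8-ethynylcatechin | C#Cc1c(OCc4ccccc4)cc(OCc4ccccc4)c2c1O[C@H](c3ccc(OCc4ccccc4)c(OCc4ccccc4)c3)[C@@H](OCc4ccccc4)C2
F7 | step 7 | (Z)-2-[2-(4-benzyloxy-2-fluorophenyl)-2-(penta-O-benzylcatechin-8-yl)ethenyl]-4,4,5,5-tetramethyl-1,3,2-dioxaborolane, boron cis to the fluoroaryl ring | CC1(C)OB(OC1(C)C)/C=C(/c1c(OCc4ccccc4)cc(OCc4ccccc4)c2c1O[C@H](c3ccc(OCc4ccccc4)c(OCc4ccccc4)c3)[C@@H](OCc4ccccc4)C2)c5ccc(OCc4ccccc4)cc5F
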